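## Retrosynthetic overview

- Numbering follows isochroman-1-one: C1 carbonyl, O2, C3, C4, C4a, C5–C8, C8a. Ring A is the arene, ring B the lactone, and the side chain is C1'–C11'. The target comes from its tribenzyl ether by hydrogenolysis. That ether comes from the flat isocoumarin by a catalyst-controlled hydrogenation of C3=C4, which sets C3.
- The isocoumarin comes from three parts in one flask: a ring A aryne (C4a≡C8a), a terminal alkyne (C4, C3 and the whole side chain) and CO2 (C1 and O2). The flask makes C4a–C4, then C8a–C1, and last O2–C3, which closes ring B. Ring A is bought, and ring B is the only ring formed.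
- Enabling feature: on ring A the oxygen-bearing C8 stands directly beside C8a. This polarises the aryne so that the nucleophile goes to C4a and the metal, then CO2, to C8a. The resulting ortho carboxylate/alkyne pair puts O2 within 6-endo reach of C3.
- The alkyne comes from (S)-1,2-epoxybutane (source of C9') and non-1-yne by epoxide opening, alkyne zipper and benzylation. The aryne precursor comes from 3,5-bis(benzyloxy)phenol by bromination, O-silylation and retro-Brook shift/triflation.

Key step: step 7

Assumption: 3,5-bis(benzyloxy)phenol is taken as a catalogue compound, and the hand of the ruthenium catalyst in step 8 (both ligand enantiomers are sold) is to be fixed by a trial run on a simple 3-alkylisocoumarin whose product configuration is known.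

## Route

Step 1
Reactants: 1 3,5-bis(benzyloxy)phenol
Product: 2 3,5-bis(benzyloxy)-2-bromophenol
Conditions: NBS (1.0 equiv), CH2Cl2, −78 °C to 0 °C
Reagents that add atoms: N-bromosuccinimide, O=C1CCC(=O)N1Br
Why: Electrophilic aromatic bromination, in which hydrogen bonding of the phenol OH to NBS in a non-polar solvent at low temperature should steer bromine to the ortho carbon C2, a site also para to one benzyloxy group and less crowded than C4 between the two benzyloxy groups.

Step 2
Reactants: 2 3,5-bis(benzyloxy)-2-bromophenol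
Product: 3 [3,5-bis(benzyloxy)-2-bromophenoxy]trimethylsilane
Conditions: (Me3Si)2NH, THF, 65 °C; concentrate
Reagents that add atoms: hexamethyldisilazane, C[Si](C)(C)N[Si](C)(C)C
Why: O-silylation of a phenol with a silazane, driven by loss of ammonia, under neutral conditions that touch neither the aryl bromide nor the benzyl ethers.

Step 3
Reactants: 3 [3,5-bis(benzyloxy)-2-bromophenoxy]trimethylsilane
Product: 6 3,5-bis(benzyloxy)-2-(trimethylsilyl)phenyl trifluoromethanesulfonate, via aryllithium 4 (not isolated), via lithium silylphenoxide 5 (not isolated)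
Conditions: n-BuLi, THF, −78 °C; then Tf2O, −78 °C to 0 °C
Reagents that add atoms: trifluoromethanesulfonic anhydride, O=S(=O)(OS(=O)(=O)C(F)(F)F)C(F)(F)F
Why: Bromine–lithium exchange gives 4, the silyl group moves from oxygen to the neighbouring carbanion (retro-Brook 1,3-shift, driven by the more stable phenoxide 5), and 5 is triflated on oxygen, the exchange at −78 °C being much faster than deprotonation of the benzyl ethers.

Step 4
Reactants: 7 non-1-yne; 8 (S)-1,2-epoxybutane
Product: 11 (3S)-tridec-5-yn-3-ol, via non-1-ynyllithium 9 (not isolated), via lithium alkoxytrifluoroborate 10 (not isolated)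
Conditions: 7, n-BuLi, THF, −78 °C; BF3·OEt2; then 8, −78 °C; aq. NH4Cl
Reagents that add atoms: none
Why: Yamaguchi–Hirao alkynylation, an SN2 opening of the BF3-activated epoxide at its unsubstituted carbon, so no bond to the stereocentre is broken and the (S) configuration of 8 becomes that of C9' of the target.

Step 5
Reactants: 11 (3S)-tridec-5-yn-3-ol
Product: 13 (3S)-tridec-12-yn-3-ol, via dipotassium alkoxide acetylide 12 (not isolated)
Conditions: KH, H2N(CH2)3NH2, 0 °C to rt; then H2O
Reagents that add atoms: none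
Why: Alkyne zipper isomerisation, in which the amide base walks the triple bond along the chain through allene–alkyne equilibria, the alkoxide-bearing carbon blocks the other direction, irreversible formation of the terminal acetylide in 12 pulls the equilibrium to C12≡C13, and the non-acidic carbinol C–H keeps the (S) centre intact.

Step 6
Reactants: 13 (3S)-tridec-12-yn-3-ol
Product: 15 (3S)-3-(benzyloxy)tridec-12-yne, via sodium alkoxide 14 (not isolated)
Conditions: NaH, BnBr, Bu4NI (cat.), THF–DMF, 0 °C to rt
Reagents that add atoms: benzyl bromide, BrCc1ccccc1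
Why: Williamson ether synthesis on oxygen only, which leaves the configuration alone, masks the alcohol against the aryne and CO2 of step 7, and gives an ether that falls off together with the aryl benzyl ethers in step 9.

Step 7
Reactants: 6 3,5-bis(benzyloxy)-2-(trimethylsilyl)phenyl trifluoromethanesulfonate; 15 (3S)-3-(benzyloxy)tridec-12-yne
Product: 21 6,8-bis(benzyloxy)-3-[(9S)-9-(benzyloxy)undecyl]-1H-isochromen-1-one, via copper acetylide 16 (not isolated), via aryne 17 (not isolated), via arylcopper 18 (not isolated), via copper carboxylate 19 (not isolated), via vinylcopper 20 (not isolated)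
Conditions: 6 (1.5 equiv), 15, (IPr)CuCl (10 mol %; IPr = 1,3-bis(2,6-diisopropylphenyl)imidazol-2-ylidene), CsF, Cs2CO3, CO2 (1 atm), MeCN–THF, 80 °C
Reagents that add atoms: carbon dioxide, O=C=O
Why: Copper-catalysed three-component coupling of an aryne, a terminal alkyne and CO2 to an isocoumarin (a known reaction type, used here on an unsymmetrical aryne): fluoride removes the silyl group of 6 and triflate leaves to give aryne 17, acetylide 16 (from 15, Cs2CO3 and the monovalent copper catalyst) adds across the strained triple bond to give arylcopper 18, CO2 inserts into its C–Cu bond to give carboxylate 19, the copper then binds the alkyne so that the carboxylate oxygen attacks C3 anti to the metal to give vinylcopper 20, and 15 protonates C4 of 20, which releases 21 and returns 16. Ring B is the only ring closed; the mode is 6-endo-dig and the closing bond is O2–C3, after C4a–C4 and C8a–C1 have been made in the same flask. Side selection on the aryne comes from the benzyloxy group on C8 beside the triple bond: its inductive pull distorts 17 so that the remote terminus C4a is the more linear and electrophilic one and negative charge (the C–Cu bond) is best placed on C8a next to oxygen, so the acetylide carbon goes to C4a, which is also the less crowded end (C5 bears only H), and CO2 ends on C8a, while the second benzyloxy group on C6 is too far from either terminus to override this. The 6-endo over 5-exo preference needed at the closure rests on the alkyl group on C3, which carries the developing positive charge of the copper-bound alkyne better than C4 (C4 hangs on C4a, a ring position meta to both alkoxy groups and ortho to the carboxylate), and on the conjugated 2-pyranone being the more stable product. CO2 capture has to outrun protonation of 18, which the electron-rich and strongly nucleophilic aryl–copper bond, the dry carbonate-buffered medium and the slow fluoride-limited release of 17 should favour. No stereocentre is formed, and the (S) centre of the chain, a benzyl ether eight methylene groups away from the alkyne, is not touched.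

Step 8
Reactants: 21 6,8-bis(benzyloxy)-3-[(9S)-9-(benzyloxy)undecyl]-1H-isochromen-1-one
Product: 22 (3R)-6,8-bis(benzyloxy)-3-[(9S)-9-(benzyloxy)undecyl]-3,4-dihydro-1H-isochromen-1-one
Conditions: chiral Ru(NHC)(diamine) catalyst (2 mol %; made from Ru(2-methylallyl)2(cod), SINpEt·HBF4, KOtBu and 1,2-diphenylethane-1,2-diamine), NaOtBu (cat.), H2 (50 bar), toluene, rt
Reagents that add atoms: none
Why: Enantioselective hydrogenation of a 3-substituted isocoumarin with a chiral ruthenium–NHC–diamine catalyst, a reaction type shown on 3-alkyl and 8-alkoxy isocoumarins, in which the catalyst pocket alone picks the face (hydrogen to the Si face of C3 gives R), the distant C9' centre has no say, and benzyl ethers, lactone and arenes are inert to this homogeneous catalyst.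

Step 9
Reactants: 22 (3R)-6,8-bis(benzyloxy)-3-[(9S)-9-(benzyloxy)undecyl]-3,4-dihydro-1H-isochromen-1-one
Product: 23 (3R)-6,8-dihydroxy-3-[(9S)-9-hydroxyundecyl]-3,4-dihydro-1H-isochromen-1-one
Conditions: H2 (1 atm), 10% Pd/C, EtOAc–MeOH, rt
Reagents that add atoms: none
Why: Catalytic hydrogenolysis of the two aryl benzyl ethers and the alkyl benzyl ether in one operation, in which the C3–O2 bond is only homobenzylic and should stay, and neither stereocentre is involved.

## Compound list

1 | 3,5-bis(benzyloxy)phenol | Oc1cc(OCc2ccccc2)cc(OCc2ccccc2)c1 | starting material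
2 | 3,5-bis(benzyloxy)-2-bromophenol | Oc1cc(OCc2ccccc2)cc(OCc2ccccc2)c1Br | intermediate
3 | [3,5-bis(benzyloxy)-2-bromophenoxy]trimethylsilane | C[Si](C)(C)Oc1cc(OCc2ccccc2)cc(OCc2ccccc2)c1Br | intermediate
4 | {2,4-bis(benzyloxy)-6-[(trimethylsilyl)oxy]phenyl}lithium | C[Si](C)(C)Oc1cc(OCc2ccccc2)cc(OCc2ccccc2)c1[Li] | intermediate
5 | lithium 3,5-bis(benzyloxy)-2-(trimethylsilyl)phenoxide | [Li+].[O-]c1cc(OCc2ccccc2)cc(OCc2ccccc2)c1[Si](C)(C)C | intermediate
6 | 3,5-bis(benzyloxy)-2-(trimethylsilyl)phenyl trifluoromethanesulfonate | C[Si](C)(C)c1c(OS(=O)(=O)C(F)(F)F)cc(OCc2ccccc2)cc1OCc1ccccc1 | intermediate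
7 | non-1-yne | C#CCCCCCCC | starting material
8 | (S)-1,2-epoxybutane | CC[C@H]1CO1 | starting material
9 | non-1-ynyllithium | [Li]C#CCCCCCCC | intermediate
10 | lithium trifluoro[(3S)-tridec-5-yn-3-yloxy]borate | [Li+].CC[C@H](O[B-](F)(F)F)CC#CCCCCCCC | intermediate
11 | (3S)-tridec-5-yn-3-ol | CC[C@H](O)CC#CCCCCCCC | intermediate
12 | dipotassium salt (alkoxide and acetylide) of (3S)-tridec-12-yn-3-ol | [K+].[K+].CC[C@H]([O-])CCCCCCCCC#[C-] | intermediate
13 | (3S)-tridec-12-yn-3-ol | CC[C@H](O)CCCCCCCCC#C | intermediate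
14 | sodium (3S)-tridec-12-yn-3-olate | [Na+].CC[C@H]([O-])CCCCCCCCC#C | intermediate
15 | (3S)-3-(benzyloxy)tridec-12-yne | CC[C@H](OCc1ccccc1)CCCCCCCCC#C | intermediate
16 | [(11S)-11-(benzyloxy)tridec-1-yn-1-yl](IPr)copper | CC[C@H](OCc1ccccc1)CCCCCCCCC#C[Cu]=C1N(c2c(C(C)C)cccc2C(C)C)C=CN1c1c(C(C)C)cccc1C(C)C | intermediate
17 | 3,5-bis(benzyloxy)benzyne (1,2-didehydrobenzene) | C1#CC(OCc2ccccc2)=CC(OCc2ccccc2)=C1 | intermediate
18 | {2,4-bis(benzyloxy)-6-[(11S)-11-(benzyloxy)tridec-1-yn-1-yl]phenyl}(IPr)copper | CC[C@H](OCc1ccccc1)CCCCCCCCC#Cc1cc(OCc2ccccc2)cc(OCc2ccccc2)c1[Cu]=C1N(c2c(C(C)C)cccc2C(C)C)C=CN1c1c(C(C)C)cccc1C(C)C | intermediate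
19 | (IPr)copper 2,4-bis(benzyloxy)-6-[(11S)-11-(benzyloxy)tridec-1-yn-1-yl]benzoate | CC[C@H](OCc1ccccc1)CCCCCCCCC#Cc1cc(OCc2ccccc2)cc(OCc2ccccc2)c1C(=O)O[Cu]=C1N(c2c(C(C)C)cccc2C(C)C)C=CN1c1c(C(C)C)cccc1C(C)C | intermediate
20 | {6,8-bis(benzyloxy)-3-[(9S)-9-(benzyloxy)undecyl]-1-oxo-1H-isochromen-4-yl}(IPr)copper | CC[C@H](OCc1ccccc1)CCCCCCCCC1=C([Cu]=C2N(c3c(C(C)C)cccc3C(C)C)C=CN2c2c(C(C)C)cccc2C(C)C)c2cc(OCc3ccccc3)cc(OCc3ccccc3)c2C(=O)O1 | intermediate
21 | 6,8-bis(benzyloxy)-3-[(9S)-9-(benzyloxy)undecyl]-1H-isochromen-1-one | CC[C@H](OCc1ccccc1)CCCCCCCCC1=Cc2cc(OCc3ccccc3)cc(OCc3ccccc3)c2C(=O)O1 | intermediate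
22 | (3R)-6,8-bis(benzyloxy)-3-[(9S)-9-(benzyloxy)undecyl]-3,4-dihydro-1H-isochromen-1-one | CC[C@H](OCc1ccccc1)CCCCCCCC[C@@H]1Cc2cc(OCc3ccccc3)cc(OCc3ccccc3)c2C(=O)O1 | intermediate
23 | (3R)-6,8-dihydroxy-3-[(9S)-9-hydroxyundecyl]-3,4-dihydro-1H-isochromen-1-one | CC[C@H](O)CCCCCCCC[C@@H]1Cc2cc(O)cc(O)c2C(=O)O1 | target

## Step count and risks

Total step count: 9. Longest linear sequence: 6 (steps 1–3 or steps 4–6, then steps 7–9).

**Step 7.**
- What may go wrong: the arylcopper may be protonated by the alkyne before it takes up CO2. Reversible carboxylation of the acetylide may starve the aryne of its partner. The closure may also drift to the 5-exo mode.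
- Fallback: the three bonds are made one at a time by cross-coupling chemistry. It sets out from 1 and 15 and comes back to the route at 21.
- Ortho-selective formylation of 1 (MgCl2, Et3N, paraformaldehyde, MeCN, reflux; Casnati–Skattebøl reaction) gives 2,4-bis(benzyloxy)-6-hydroxybenzaldehyde F1.
- Tf2O and pyridine convert this into 3,5-bis(benzyloxy)-2-formylphenyl trifluoromethanesulfonate F2.
- Sonogashira coupling with 15 (PdCl2(PPh3)2, CuI, Et3N, DMF) gives 2,4-bis(benzyloxy)-6-[(11S)-11-(benzyloxy)tridec-1-yn-1-yl]benzaldehyde F3.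
- Pinnick oxidation (NaClO2, NaH2PO4, 2-methyl-2-butene) gives 2,4-bis(benzyloxy)-6-[(11S)-11-(benzyloxy)tridec-1-yn-1-yl]benzoic acid F4.
- AgOTf-catalysed 6-endo-dig cycloisomerisation in CH2Cl2 then closes ring B to 21.

**Step 8.**
- What may go wrong: facial selectivity may be poor, or turnover may stall, on a substrate with a benzyloxy group beside the lactone carbonyl and a long lipophilic chain.
- Fallback: the enol lactone is opened and the stereocentre is set by a biocatalytic ketone reduction. It sets out from 21 and comes back at 22.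
- KOH in aqueous THF–MeOH followed by mild acidification gives 2,4-bis(benzyloxy)-6-[(11S)-11-(benzyloxy)-2-oxotridecyl]benzoic acid F5.
- A ketoreductase picked from a screening panel (NADP+, glucose, glucose dehydrogenase, buffer with DMSO) reduces its salt to 2,4-bis(benzyloxy)-6-[(2R,11S)-11-(benzyloxy)-2-hydroxytridecyl]benzoic acid F6.
- F6 lactonises with catalytic TsOH in toluene to 22.

**Step 1.**
- What may go wrong: bromination may occur at C4 between the two benzyloxy groups, or twice.
- Fallback: the carbon–silicon bond is made by directed ortho-metalation, with no halogenation. It sets out from 1 and comes back at 5.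
- ClC(O)NEt2 and NaH give 3,5-bis(benzyloxy)phenyl diethylcarbamate F7.
- s-BuLi and TMEDA at −78 °C lithiate the position flanked by the carbamate and a benzyloxy group, and TMSCl gives 3,5-bis(benzyloxy)-2-(trimethylsilyl)phenyl diethylcarbamate F8.
- LiAlH4 in THF removes the carbamoyl group to give 3,5-bis(benzyloxy)-2-(trimethylsilyl)phenol F9.
- n-BuLi at −78 °C turns F9 into phenoxide 5, which is triflated as in step 3.

## Further compounds

F1 | step 7 | 2,4-bis(benzyloxy)-6-hydroxybenzaldehyde | O=Cc1c(O)cc(OCc2ccccc2)cc1OCc1ccccc1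
F2 | step 7 | 3,5-bis(benzyloxy)-2-formylphenyl trifluoromethanesulfonate | O=Cc1c(OS(=O)(=O)C(F)(F)F)cc(OCc2ccccc2)cc1OCc1ccccc1
F3 | step 7 | 2,4-bis(benzyloxy)-6-[(11S)-11-(benzyloxy)tridec-1-yn-1-yl]benzaldehyde | CC[C@H](OCc1ccccc1)CCCCCCCCC#Cc1cc(OCc2ccccc2)cc(OCc2ccccc2)c1C=O
F4 | step 7 | 2,4-bis(benzyloxy)-6-[(11S)-11-(benzyloxy)tridec-1-yn-1-yl]benzoic acid | CC[C@H](OCc1ccccc1)CCCCCCCCC#Cc1cc(OCc2ccccc2)cc(OCc2ccccc2)c1C(=O)O
F5 | step 8 | 2,4-bis(benzyloxy)-6-[(11S)-11-(benzyloxy)-2-oxotridecyl]benzoic acid | CC[C@H](OCc1ccccc1)CCCCCCCCC(=O)Cc1cc(OCc2ccccc2)cc(OCc2ccccc2)c1C(=O)O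
F6 | step 8 | 2,4-bis(benzyloxy)-6-[(2R,11S)-11-(benzyloxy)-2-hydroxytridecyl]benzoic acid | CC[C@H](OCc1ccccc1)CCCCCCCC[C@@H](O)Cc1cc(OCc2ccccc2)cc(OCc2ccccc2)c1C(=O)O
F7 | step 1 | 3,5-bis(benzyloxy)phenyl diethylcarbamate | CCN(CC)C(=O)Oc1cc(OCc2ccccc2)cc(OCc2ccccc2)c1
F8 | step 1 | 3,5-bis(benzyloxy)-2-(trimethylsilyl)phenyl diethylcarbamate | CCN(CC)C(=O)Oc1cc(OCc2ccccc2)cc(OCc2ccccc2)c1[Si](C)(C)C
F9 | step 1 | 3,5-bis(benzyloxy)-2-(trimethylsilyl)phenol | Oc1cc(OCc2ccccc2)cc(OCc2ccccc2)c1[Si](C)(C)C
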